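**Plan**
1. Retrosynthesis cuts first the bond from coumarin C8 to the ketone carbon, then in one [4+2] event the two cyclohexene bonds CH2–CH2 (C3–C4) and CH(Me)–CH (C5–C6), and last the prenyl group at C6 and the pyranone ring of the coumarin. Cyclohexene numbering: C1 bears the acyl group, C5 the methyl, C6 the hydroxyethyl.
2. Enabling feature: the ketone carbon, C1, C6, the carbinol carbon and its oxygen form a γ-hydroxy enone, which folds into a butenolide ring (O–C(=O)–C1=C6–CHMe). Its C1=C6 bond with a vinyl group (C2=C3) on C1 is an electron-poor diene, one face of which is shielded by the ring methyl.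
3. Forward, acyl part: the butenolide ring is made first from (S)-but-3-yn-2-ol, then the cyclohexene is closed by an inverse-electron-demand Diels–Alder reaction with benzyl (Z)-propenyl ether. The benzyloxy helper is removed by debenzylation and Barton–McCombie deoxygenation.
4. Forward, aryl part: Pechmann condensation, C8 iodination, then a 7-O-(1,1-dimethylallyl) ether and Claisen shift to C6. The C8 arylmagnesium opens the lactone, which releases ketone and alcohol together and gives the target without protecting groups.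
5. Stereochemistry: the carbinol centre comes from the chiral pool; C6 is set by approach anti to the butenolide methyl; C5 is set by the endo mode with retention of the Z geometry of the enol ether.

Key step: step 5

Remark: the target is taken as the open γ-hydroxy ketone drawn (not its cyclic hemiketal); the SMILES is read as (5R,6R) in the cyclohexene with a (1S)-1-hydroxyethyl group, methyl and hydroxyethyl cis.

**Step 1**
Reactants: 1 (S)-but-3-yn-2-ol; 2 vinyl bromide
Product: 3 (S)-hex-5-en-3-yn-2-ol
Conditions: PdCl2(PPh3)2 (2 mol %), CuI (4 mol %), iPr2NH, THF, 0 °C to rt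
Reagents that add atoms: none
Why: Sonogashira coupling of a terminal alkyne with a vinyl halide, which tolerates the free propargylic alcohol and does not touch the stereocentre.

**Step 2**
Reactants: 3 (S)-hex-5-en-3-yn-2-ol
Product: 5 (2S,3Z)-4-iodohexa-3,5-dien-2-ol, via cyclic alkenylalanate 4 (not isolated)
Conditions: NaAlH2(OCH2CH2OMe)2 (Red-Al), THF, 0 °C to rt; then I2, THF, −78 to 0 °C
Reagents that add atoms: iodine (II)
Why: Alkoxide-directed trans-hydroalumination of the propargylic alcohol places aluminium on the distal alkyne carbon inside a five-membered alanate, and iodinolysis with retention should give the Z iodide with iodine cis to the carbinol carbon.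

**Step 3**
Reactants: 5 (2S,3Z)-4-iodohexa-3,5-dien-2-ol
Product: 6 (5S)-3-ethenyl-5-methylfuran-2(5H)-one
Conditions: PdCl2(PPh3)2 (3 mol %), CO (1 atm), K2CO3, THF, rt
Reagents that add atoms: carbon monoxide ([C-]#[O+])
Why: Palladium-catalysed carbonylative lactonization of a (Z)-γ-iodo allylic alcohol (oxidative addition, CO insertion, capture of the acyl group by the cis hydroxyl) should close the butenolide with the carbinol centre unchanged; the diene is kept cold in solution and used at once.

**Step 4**
Reactants: 7 allyl benzyl ether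
Product: 8 benzyl (Z)-prop-1-enyl ether
Conditions: KOtBu (0.2 equiv), DMSO, rt
Reagents that add atoms: none
Why: Base-catalysed isomerization of an allyl ether to a propenyl ether, which should give mainly the Z isomer through the cis-configured, potassium-bridged oxyallyl anion.

**Step 5**
Reactants: 6 (5S)-3-ethenyl-5-methylfuran-2(5H)-one; 8 benzyl (Z)-prop-1-enyl ether
Product: 9 (3S,3aR,4S,5R)-5-(benzyloxy)-3,4-dimethyl-3a,4,5,6-tetrahydro-2-benzofuran-1(3H)-one
Conditions: 8 (5 equiv), BHT (cat.), toluene, 110 °C, sealed tube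
Reagents that add atoms: none
Why: A concerted, asynchronous inverse-electron-demand Diels–Alder reaction is expected, in which the HOMO of enol ether 8 meets the LUMO of the semicyclic diene of 6 (furanone C3=C4 bond plus the vinyl group), lowered by the lactone carbonyl on the internal diene carbon. The closest known reaction type is the cycloaddition of 2-alkoxycarbonyl-1,3-dienes with enol ethers. The cyclohexene ring is closed by intermolecular [4+2] annulation (bonds C3a–C4 and C5–C6 of 9) and ends fused to the lactone at the former furanone C3–C4 bond. C3a is set by approach of 8 anti to the ring methyl; C4 is set by the endo position of the cis-related benzyloxy and methyl groups under the diene with suprafacial retention of the Z geometry, which puts the methyl cis to lactone carbon C3; C5 forms alongside and is erased later. The step needs regioselectivity, which the polarization secures (methyl-bearing nucleophilic carbon of 8 to the β-carbon of the unsaturated lactone, oxygen-bearing carbon to the vinyl terminus), face selectivity, which the ring methyl secures, and endo selectivity, which rests on the usual endo preference of the alkoxy group of an enol ether.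

**Step 6**
Reactants: 9 (3S,3aR,4S,5R)-5-(benzyloxy)-3,4-dimethyl-3a,4,5,6-tetrahydro-2-benzofuran-1(3H)-one
Product: 10 (3S,3aR,4S,5R)-5-hydroxy-3,4-dimethyl-3a,4,5,6-tetrahydro-2-benzofuran-1(3H)-one
Conditions: BCl3, C6HMe5, CH2Cl2, −78 °C; then MeOH
Reagents that add atoms: none
Why: Lewis-acid debenzylation with a cation scavenger cleaves the benzyl–oxygen bond only, so the unsaturated lactone and all stereocentres should survive.

**Step 7**
Reactants: 10 (3S,3aR,4S,5R)-5-hydroxy-3,4-dimethyl-3a,4,5,6-tetrahydro-2-benzofuran-1(3H)-one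
Product: 11 O-[(3S,3aR,4S,5R)-3,4-dimethyl-1-oxo-1,3,3a,4,5,6-hexahydro-2-benzofuran-5-yl] O-phenyl carbonothioate
Conditions: PhOC(S)Cl, pyridine, DMAP (cat.), CH2Cl2, rt
Reagents that add atoms: O-phenyl carbonochloridothioate (ClC(=S)Oc1ccccc1)
Why: Thioacylation of the secondary alcohol gives the radical precursor for a Barton–McCombie deoxygenation without change at any stereocentre.

**Step 8**
Reactants: 11 O-[(3S,3aR,4S,5R)-3,4-dimethyl-1-oxo-1,3,3a,4,5,6-hexahydro-2-benzofuran-5-yl] O-phenyl carbonothioate
Product: 12 (3S,3aR,4R)-3,4-dimethyl-3a,4,5,6-tetrahydro-2-benzofuran-1(3H)-one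
Conditions: Bu3SnH, AIBN (cat.), toluene, 90 °C
Reagents that add atoms: none
Why: Barton–McCombie radical deoxygenation removes the helper oxygen through a secondary alkyl radical that is reduced by the tin hydride, which leaves the C3, C3a and C4 centres and the conjugated alkene as they are.

**Step 9**
Reactants: 13 5-methoxybenzene-1,3-diol; 14 ethyl 2-methyl-3-oxobutanoate
Product: 15 7-hydroxy-5-methoxy-3,4-dimethyl-2H-chromen-2-one
Conditions: H2SO4 (75% aq.), 0 °C to rt
Reagents that add atoms: none
Why: Pechmann condensation, in which ring closure at either of the two equivalent positions between OH and OMe (para to the other hydroxyl) should give mainly the 5-methoxy-7-hydroxy isomer; the minor 5-hydroxy-7-methoxy isomer is to be removed by crystallization.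

**Step 10**
Reactants: 15 7-hydroxy-5-methoxy-3,4-dimethyl-2H-chromen-2-one
Product: 16 7-hydroxy-8-iodo-5-methoxy-3,4-dimethyl-2H-chromen-2-one
Conditions: NIS (1.0 equiv), CF3CO2H (cat.), MeCN, 0 °C
Reagents that add atoms: N-iodosuccinimide (O=C1CCC(=O)N1I)
Why: Electrophilic aromatic iodination should go to C8, the position ortho to the free hydroxyl and para to the methoxy group that 7-hydroxycoumarins prefer.

**Step 11**
Reactants: 16 7-hydroxy-8-iodo-5-methoxy-3,4-dimethyl-2H-chromen-2-one; 17 3-chloro-3-methylbut-1-yne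
Product: 18 8-iodo-5-methoxy-3,4-dimethyl-7-[(2-methylbut-3-yn-2-yl)oxy]-2H-chromen-2-one
Conditions: DBU, CuCl2 (0.1 mol %), MeCN, 0 °C
Reagents that add atoms: none
Why: Copper-catalysed O-alkylation of a phenol with a tertiary propargylic chloride gives the 1,1-dimethylpropargyl aryl ether under mild conditions that leave the aryl iodide alone.

**Step 12**
Reactants: 18 8-iodo-5-methoxy-3,4-dimethyl-7-[(2-methylbut-3-yn-2-yl)oxy]-2H-chromen-2-one
Product: 19 8-iodo-5-methoxy-3,4-dimethyl-7-[(2-methylbut-3-en-2-yl)oxy]-2H-chromen-2-one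
Conditions: H2 (1 atm), Pd/CaCO3 poisoned with Pb(OAc)2 (Lindlar catalyst), quinoline, EtOAc, rt
Reagents that add atoms: none
Why: Lindlar semihydrogenation of the terminal alkyne to the alkene on the poisoned catalyst should stop at the 1,1-dimethylallyl ether and spare the aryl iodide and the pyranone double bond.

**Step 13**
Reactants: 19 8-iodo-5-methoxy-3,4-dimethyl-7-[(2-methylbut-3-en-2-yl)oxy]-2H-chromen-2-one
Product: 21 7-hydroxy-8-iodo-5-methoxy-3,4-dimethyl-6-(3-methylbut-2-en-1-yl)-2H-chromen-2-one, via prenyl cyclohexadienone 20 (not isolated)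
Conditions: PhNEt2, 140 °C
Reagents that add atoms: none
Why: Aromatic Claisen rearrangement ([3,3] shift) of the 1,1-dimethylallyl ether delivers a prenyl group to C6, the only ortho position that can rearomatize because C8 is blocked by iodine.

**Step 14**
Reactants: 21 7-hydroxy-8-iodo-5-methoxy-3,4-dimethyl-6-(3-methylbut-2-en-1-yl)-2H-chromen-2-one; 12 (3S,3aR,4R)-3,4-dimethyl-3a,4,5,6-tetrahydro-2-benzofuran-1(3H)-one
Product: 23 7-hydroxy-8-{[(5R,6R)-6-[(1S)-1-hydroxyethyl]-5-methylcyclohex-1-en-1-yl]carbonyl}-5-methoxy-3,4-dimethyl-6-(3-methylbut-2-en-1-yl)-2H-chromen-2-one (target), via dimagnesiated aryl phenoxide 22 (not isolated)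
Conditions: MeMgCl (1.0 equiv), THF, −30 °C; iPrMgCl·LiCl (1.1 equiv), −30 to −10 °C; then 12, −30 °C to rt; aq. NH4Cl
Reagents that add atoms: none
Why: Iodine–magnesium exchange on the iodophenol, protected in the flask as its magnesium phenoxide, gives a hindered arylmagnesium whose 1,2-addition to the lactone should stop at the tetrahedral magnesium hemiketal, so that work-up releases the aryl ketone and the secondary alcohol at once with no stereocentre touched.

**Compound list**
1 | (S)-but-3-yn-2-ol | C#C[C@H](C)O | starting material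
2 | vinyl bromide (bromoethene) | C=CBr | starting material
3 | (S)-hex-5-en-3-yn-2-ol | C=CC#C[C@H](C)O | intermediate
4 | cyclic alkenylalanate: sodium (5S)-2,2-bis(2-methoxyethoxy)-5-methyl-3-vinyl-2,5-dihydro-1,2-oxaaluminol-2-uide | C=CC1=C[C@H](C)O[Al-]1(OCCOC)OCCOC.[Na+] | intermediate
5 | (2S,3Z)-4-iodohexa-3,5-dien-2-ol | C=C/C(I)=C/[C@H](C)O | intermediate
6 | (5S)-3-ethenyl-5-methylfuran-2(5H)-one | C=CC1=C[C@H](C)OC1=O | intermediate
7 | allyl benzyl ether | C=CCOCc1ccccc1 | starting material
8 | benzyl (Z)-prop-1-enyl ether | C/C=C\OCc1ccccc1 | intermediate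
9 | (3S,3aR,4S,5R)-5-(benzyloxy)-3,4-dimethyl-3a,4,5,6-tetrahydro-2-benzofuran-1(3H)-one | O=C1O[C@@H](C)[C@@H]2[C@H](C)[C@H](OCc3ccccc3)CC=C12 | intermediate
10 | (3S,3aR,4S,5R)-5-hydroxy-3,4-dimethyl-3a,4,5,6-tetrahydro-2-benzofuran-1(3H)-one | O=C1O[C@@H](C)[C@@H]2[C@H](C)[C@H](O)CC=C12 | intermediate
11 | O-[(3S,3aR,4S,5R)-3,4-dimethyl-1-oxo-1,3,3a,4,5,6-hexahydro-2-benzofuran-5-yl] O-phenyl carbonothioate | O=C1O[C@@H](C)[C@@H]2[C@H](C)[C@H](OC(=S)Oc3ccccc3)CC=C12 | intermediate
12 | (3S,3aR,4R)-3,4-dimethyl-3a,4,5,6-tetrahydro-2-benzofuran-1(3H)-one | O=C1O[C@@H](C)[C@@H]2[C@H](C)CCC=C12 | intermediate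
13 | 5-methoxybenzene-1,3-diol | COc1cc(O)cc(O)c1 | starting material
14 | ethyl 2-methyl-3-oxobutanoate | CCOC(=O)C(C)C(C)=O | starting material
15 | 7-hydroxy-5-methoxy-3,4-dimethyl-2H-chromen-2-one | COc1cc(O)cc2oc(=O)c(C)c(C)c12 | intermediate
16 | 7-hydroxy-8-iodo-5-methoxy-3,4-dimethyl-2H-chromen-2-one | COc1cc(O)c(I)c2oc(=O)c(C)c(C)c12 | intermediate
17 | 3-chloro-3-methylbut-1-yne | CC(C)(Cl)C#C | starting material
18 | 8-iodo-5-methoxy-3,4-dimethyl-7-[(2-methylbut-3-yn-2-yl)oxy]-2H-chromen-2-one | COc1cc(OC(C)(C)C#C)c(I)c2oc(=O)c(C)c(C)c12 | intermediate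
19 | 8-iodo-5-methoxy-3,4-dimethyl-7-[(2-methylbut-3-en-2-yl)oxy]-2H-chromen-2-one | COc1cc(OC(C)(C)C=C)c(I)c2oc(=O)c(C)c(C)c12 | intermediate
20 | prenyl cyclohexadienone: 8-iodo-5-methoxy-3,4-dimethyl-6-(3-methylbut-2-en-1-yl)-2H-chromene-2,7(6H)-dione | COC1=C2C(C)=C(C)C(=O)OC2=C(I)C(=O)C1CC=C(C)C | intermediate
21 | 7-hydroxy-8-iodo-5-methoxy-3,4-dimethyl-6-(3-methylbut-2-en-1-yl)-2H-chromen-2-one | COc1c(CC=C(C)C)c(O)c(I)c2oc(=O)c(C)c(C)c12 | intermediate
22 | dimagnesiated aryl phenoxide: 8-(chloromagnesio)-7-(chloromagnesiooxy)-5-methoxy-3,4-dimethyl-6-(3-methylbut-2-en-1-yl)-2H-chromen-2-one | COc1c(CC=C(C)C)c(O[Mg]Cl)c([Mg]Cl)c2oc(=O)c(C)c(C)c12 | intermediate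
23 | 7-hydroxy-8-{[(5R,6R)-6-[(1S)-1-hydroxyethyl]-5-methylcyclohex-1-en-1-yl]carbonyl}-5-methoxy-3,4-dimethyl-6-(3-methylbut-2-en-1-yl)-2H-chromen-2-one | COc1c(CC=C(C)C)c(O)c(C(=O)C2=CCC[C@@H](C)[C@H]2[C@H](C)O)c2oc(=O)c(C)c(C)c12 | target

**Total step count:** 14.
**Longest linear sequence:** 8 steps (steps 1, 2, 3, 5, 6, 7, 8, 14).

**Steps most likely to fail**

Step 5. The methyl group of the Z ether has to sit endo, next to the lactone ring; competition from the exo mode, or dimerization of the diene before it is intercepted, would mean poor control at the methyl-bearing carbon. The fallback sets out from 6 and comes back at 9. Benzyl prop-2-ynyl ether (commercial) is isomerized with catalytic KOtBu to benzyl propa-1,2-dienyl ether F1. F1 should add to 6 through its enol ether double bond, central carbon to the lactone β-carbon, to give (3S,3aR,5R)-5-(benzyloxy)-3-methyl-4-methylidene-3a,4,5,6-tetrahydro-2-benzofuran-1(3H)-one F2; here no dienophile substituent has to take an endo position at that carbon. Hydrogenation of the exocyclic alkene alone (H2, RhCl(PPh3)3, benzene) from the face opposite to lactone carbon C3 and the benzyloxy group would then set the methyl centre and give 9.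

Step 14. Acylation of the hindered arylmagnesium by the lactone may be slow, so that γ-deprotonation of the lactone, attack on a coumarin carbonyl, or ring closure of the phenoxide onto the new enone competes. The fallback sets out from 12 and comes back at 23. Reduction of 12 with (i-Bu)2AlH in CH2Cl2 at −78 °C gives (3S,3aR,4R)-3,4-dimethyl-1,3,3a,4,5,6-hexahydro-2-benzofuran-1-ol F3. Its hydroxy-enal form is more electrophilic and should take up excess 22 at low temperature to give 7-hydroxy-8-{hydroxy[(5R,6R)-6-[(1S)-1-hydroxyethyl]-5-methylcyclohex-1-en-1-yl]methyl}-5-methoxy-3,4-dimethyl-6-(3-methylbut-2-en-1-yl)-2H-chromen-2-one F4. Oxidation of the benzylic and allylic carbinol alone with MnO2 in CH2Cl2 would give 23.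

Step 9. Ring closure at the position between the two hydroxyl groups would give the 5-hydroxy-7-methoxy regioisomer, so loss of regiocontrol is the concern. The fallback sets out from 14 and comes back at 15. Pechmann condensation of 14 with phloroglucinol (commercial) gives 5,7-dihydroxy-3,4-dimethyl-2H-chromen-2-one F5. Sulfonylation of the more acidic 7-hydroxyl (TsCl, K2CO3, acetone) gives 5-hydroxy-3,4-dimethyl-2-oxo-2H-chromen-7-yl 4-methylbenzenesulfonate F6. Methylation (Me2SO4, K2CO3, acetone) gives 5-methoxy-3,4-dimethyl-2-oxo-2H-chromen-7-yl 4-methylbenzenesulfonate F7. Detosylation (KOH, aq. EtOH) gives 15 with the substitution pattern fixed.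

**Further compounds**
F1 | step 5 | benzyl propa-1,2-dienyl ether | C=C=COCc1ccccc1
F2 | step 5 | (3S,3aR,5R)-5-(benzyloxy)-3-methyl-4-methylidene-3a,4,5,6-tetrahydro-2-benzofuran-1(3H)-one | O=C1O[C@@H](C)[C@@H]2C(=C)[C@H](OCc3ccccc3)CC=C12
F3 | step 14 | (3S,3aR,4R)-3,4-dimethyl-1,3,3a,4,5,6-hexahydro-2-benzofuran-1-ol | OC1O[C@@H](C)[C@@H]2[C@H](C)CCC=C12
F4 | step 14 | 7-hydroxy-8-{hydroxy[(5R,6R)-6-[(1S)-1-hydroxyethyl]-5-methylcyclohex-1-en-1-yl]methyl}-5-methoxy-3,4-dimethyl-6-(3-methylbut-2-en-1-yl)-2H-chromen-2-one | COc1c(CC=C(C)C)c(O)c(C(O)C2=CCC[C@@H](C)[C@H]2[C@H](C)O)c2oc(=O)c(C)c(C)c12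
F5 | step 9 | 5,7-dihydroxy-3,4-dimethyl-2H-chromen-2-one | Cc1c(C)c2c(O)cc(O)cc2oc1=O
F6 | step 9 | 5-hydroxy-3,4-dimethyl-2-oxo-2H-chromen-7-yl 4-methylbenzenesulfonate | Cc1ccc(cc1)S(=O)(=O)Oc1cc(O)c2c(C)c(C)c(=O)oc2c1
F7 | step 9 | 5-methoxy-3,4-dimethyl-2-oxo-2H-chromen-7-yl 4-methylbenzenesulfonate | COc1cc(OS(=O)(=O)c2ccc(C)cc2)cc2oc(=O)c(C)c(C)c12
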